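The constants belong to no real substance.

Catalyst intermediate A is the form to watch in this run: its coupling with coupling partner is the step that makes left-handed product.

| flask | left-handed substrate | gas | free catalyst | right-handed substrate | temperature | time | remark |
|---|---|---|---|---|---|---|---|
| blue | 17 mM | 3.4 mM (held) | 0.43 mM | 17 mM | −10 °C | 6.0 h |  |
| teal | 17 mM | 3.4 mM (held) | 0.43 mM | 17 mM |  | 6.0 h | at −10 °C until 3.0 h, from then on at 40 °C |
| violet | 17 mM | 3.4 mM (held) | 0.43 mM | 17 mM | 40 °C | 6.0 h |  |
| grey | 17 mM | 3.4 mM (held) | 0.43 mM | 17 mM | 15 °C | 6.0 h |  |

    coupling partner + catalyst intermediate B → free catalyst + right-handed product (k1 = 11.3 M⁻¹ min⁻¹, Ea1 = 67.0 kJ mol⁻¹)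
    gas ⇌ coupling partner, rate k2*(csat - [coupling partner]) (k2 = 0.0808 min⁻¹, csat = 3.4 mM)
    free catalyst + right-handed substrate ⇌ catalyst intermediate B (K3 = 23 M⁻¹, k3 = 171 M⁻¹ min⁻¹, Ea3 = 43.0 kJ mol⁻¹, ΔH3 = −3.00 kJ mol⁻¹)
    free catalyst + left-handed substrate ⇌ catalyst intermediate A (K4 = 142 M⁻¹, k4 = 131 M⁻¹ min⁻¹, Ea4 = 52.0 kJ mol⁻¹, ΔH4 = −34.0 kJ mol⁻¹)
    free catalyst → spent catalyst (k5 = 0.00422 min⁻¹, Ea5 = 101 kJ mol⁻¹)
    coupling partner + catalyst intermediate A → free catalyst + left-handed product (k6 = 184 M⁻¹ min⁻¹, Ea6 = 42.0 kJ mol⁻¹)
    (constants at 40 °C)

- free catalyst is single-handed; left-handed substrate and right-handed substrate are mirror images of each other, charged as a racemate, each of them at the stated concentration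
- at the start none of coupling partner is dissolved
- constants are those at 40 °C; use the activation energies and enthalpies for any other temperature

1. the flask with the highest amount of left-handed product, in percent of the left-handed substrate and right-handed substrate together charged ("all alike" if they lie within 1.5 percentage points) (blue / teal / violet / grey / all alike)
2. final left-handed product, as a percentage of the left-handed substrate and right-handed substrate together charged, in blue
3. final left-handed product, as a percentage of the left-handed substrate and right-handed substrate together charged, in teal
4. final left-handed product, as a percentage of the left-handed substrate and right-handed substrate together charged, in violet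
5. final left-handed product, as a percentage of the left-handed substrate and right-handed substrate together charged, in grey

My own reckoning is made for blue and goes no further. In blue, coupling partner starts at zero but fills towards 3.4 mM with a time of 12.4 min, short beside 6.0 h, so the coupling is taken as pseudo-first-order at saturation. In blue, free catalyst dies with a life of 6270 h, far longer than the run, so the charge of catalyst is held whole.

At −10 °C the coupling constant of catalyst intermediate A falls to 8.58 M⁻¹ min⁻¹, so in blue a molecule of it waits 34.3 min for its partner. The first extreme puts the catalyst permanently in that form, as if binding cost no time, and gives a ceiling of 13.3%.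

The second extreme makes coupling instantaneous, so that the catalyst in blue waits for left-handed substrate and for nothing in the coupling. Binding has the constant 2.95 M⁻¹ min⁻¹. Catalyst intermediate B also parks catalyst: it falls back in 3.86 min but couples in 3460 min, so it is taken to stand in equilibrium with free catalyst at the constant 28.6 M⁻¹. The wait at the full charge is 29.7 min, and the ceiling is 15.3%, higher than the first.

In this reckoning the catalyst in blue pays both waits in each round, so they add. The round time τ, the mean time one catalyst takes to make one left-handed product, is the wait for substrate plus the wait for partner. With the charge held at its start, the sum gives 7.12%. That much product draws left-handed substrate down, so its curve is replaced by its mean, 15.8 mM. The substrate wait becomes 32.0 min, τ becomes 66.2 min, and blue comes to 6.88%. The two waits are alike, so blue lands near half of the lower ceiling.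

The forecast differs slightly from this, putting blue at 6.4% (5.5% to 7.3%). It gives teal 38% (33% to 43%), violet 46% (41% to 50%) and grey 30% (26% to 34%), and it names violet as highest, with “the cold flask limited by slow turnover”.

The simulation gives 6.27% in blue, 37.5% in teal, 46.0% in violet and 29.5% in grey, so violet stands highest, as forecast. At 6.00 h, blue holds 49.2% of its catalyst as catalyst intermediate A. Read back from blue's yield, the mean round took 72.6 min, longer than the reckoned 66.2 min. Carried to the neighbour of blue charged with 0.73 mM of free catalyst, that round time gives 10.6%, and the neighbour stands at 10.3%.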